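**Retrosynthetic overview**

- The strategy rests on ring A of the 2H-chromene: meta oxygens on C5 and C8a, carbon substituents on C4a, C6 and C7, and a single hydrogen on C8. This pattern is assembled in one operation from a 3,4-disubstituted cyclobutenone and a prenyl-bearing siloxyalkyne, so no aromatic substitution has to choose between C4a, C6 and C8.
- Target 26 ⇐ acetate 25 ⇐ phenol 24: the pyran ring is closed last, by oxidative 6-endo attack of O1 (on C8a) on the C4a prenyl group while O5 is masked as an acetate.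
- 24 ⇐ resorcinol monosilyl ether 22 ⇐ cyclobutenone 11 + siloxyalkyne 17: the benzannulation forms C5–C4a, C8a–C8 and C5–C6 and delivers the two oxygens differentiated.
- 11 ⇐ 3-ethoxycyclobutenone 5 (ketene from acid 1 + ethoxyacetylene 3) + an arylethyllithium from tyrosol 6; 17 ⇐ enyne 14 ⇐ prenyl bromide 12 + ethynylmagnesium bromide 13.
- Ring order: the hydroxyphenyl ring is bought with tyrosol; ring A is formed in step 8; the pyran ring in step 11.

Key step: step 8

Remark: 1, 3 (hexane solution) and 13 (THF solution) are taken as purchasable. Compounds 5, 10, 11, 19 and 21 carry stereocentres and are used as racemates or diastereomer mixtures; all of these centres disappear on aromatization, and the target is achiral.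

**Route**

Step 1
Reactants: 1 5-methylhex-4-enoic acid
Product: 2 5-methylhex-4-enoyl chloride
Conditions: (COCl)2, DMF (cat.), CH2Cl2, 0 °C → rt; concentrate and use crude
Reagents that add atoms: oxalyl chloride, O=C(Cl)C(=O)Cl
Why: Standard acid chloride formation through the Vilsmeier-type chloroiminium catalyst, mild enough to leave the trisubstituted alkene untouched.

Step 2
Reactants: 2 5-methylhex-4-enoyl chloride; 3 ethoxyacetylene
Product: 5 3-ethoxy-4-(3-methylbut-2-en-1-yl)cyclobut-2-en-1-one (racemic), via prenylketene 4 (not isolated)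
Conditions: Et3N, Et2O, slow addition of 2 to 3 (2.5 equiv), rt → 35 °C
Reagents that add atoms: none
Why: Dehydrochlorination gives the aldoketene, which undergoes ketene–alkyne [2+2] cycloaddition with the electron-rich alkyne, the unsubstituted alkyne carbon bonding to the ketene carbonyl carbon so that ethoxy sits on C3 and prenyl on C4.

Step 3
Reactants: 6 2-(4-hydroxyphenyl)ethanol (tyrosol)
Product: 7 4-(2-iodoethyl)phenol
Conditions: PPh3, I2, imidazole, CH2Cl2, 0 °C → rt
Reagents that add atoms: iodine, II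
Why: Appel-type iodination converts the primary alcohol through its alkoxyphosphonium salt, while the phenol is not displaced.

Step 4
Reactants: 7 4-(2-iodoethyl)phenol
Product: 8 [4-(2-iodoethyl)phenoxy]triisopropylsilane
Conditions: TIPSOTf, 2,6-lutidine, CH2Cl2, 0 °C
Reagents that add atoms: triisopropylsilyl triflate, CC(C)[Si](OS(=O)(=O)C(F)(F)F)(C(C)C)C(C)C
Why: O-Silylation of the phenol with a silyl triflate and a non-nucleophilic base, which neither alkylates at the iodide nor triggers phenoxide participation.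

Step 5
Reactants: 8 [4-(2-iodoethyl)phenoxy]triisopropylsilane; 5 3-ethoxy-4-(3-methylbut-2-en-1-yl)cyclobut-2-en-1-one
Product: 11 4-(3-methylbut-2-en-1-yl)-3-{2-[4-(triisopropylsilyloxy)phenyl]ethyl}cyclobut-2-en-1-one (racemic), via arylethyllithium 9 (not isolated), via cyclobutenol adduct 10 (not isolated)
Conditions: t-BuLi (2.1 equiv), Et2O/pentane, −78 °C; then 5, −78 °C; then 1 M HCl, THF, 0 °C → rt
Reagents that add atoms: water, O
Why: Iodine–lithium exchange, 1,2-addition to the vinylogous ester carbonyl and acid hydrolysis with loss of ethanol (Stork–Danheiser-type carbonyl transposition) place the arylethyl group on C3 of the new enone and leave the prenyl group on C4.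

Step 6
Reactants: 12 1-bromo-3-methylbut-2-ene (prenyl bromide); 13 ethynylmagnesium bromide
Product: 14 5-methylhex-4-en-1-yne
Conditions: CuCl (5 mol%), THF, 0 °C → rt, 13 in excess; isolate by distillation
Reagents that add atoms: none
Why: Copper-catalysed coupling of an alkynyl Grignard reagent with an allylic bromide, which substitutes at the unhindered primary terminus of the prenyl system to give the skipped enyne.

Step 7
Reactants: 14 5-methylhex-4-en-1-yne
Product: 17 triisopropyl[(5-methylhex-4-en-1-yn-1-yl)oxy]silane, via lithium acetylide 15 (not isolated), via lithium ynolate 16 (not isolated)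
Conditions: LiN(SiMe3)2, THF, −78 °C; t-BuOOLi (from t-BuOOH and LiN(SiMe3)2), −78 → 0 °C; TIPSOTf, −78 → 0 °C
Reagents that add atoms: tert-butyl hydroperoxide, CC(C)(C)OO; triisopropylsilyl triflate, CC(C)[Si](OS(=O)(=O)C(F)(F)F)(C(C)C)C(C)C
Why: Electrophilic oxygen transfer from lithium tert-butyl peroxide to the lithium acetylide gives the ynolate, which the bulky silyl triflate traps on oxygen; the terminal C–H is much more acidic than the skipped CH2, so deprotonation at −78 °C is selective.

Step 8
Reactants: 11 4-(3-methylbut-2-en-1-yl)-3-{2-[4-(triisopropylsilyloxy)phenyl]ethyl}cyclobut-2-en-1-one; 17 triisopropyl[(5-methylhex-4-en-1-yn-1-yl)oxy]silane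
Product: 22 2,6-bis(3-methylbut-2-en-1-yl)-5-{2-[4-(triisopropylsilyloxy)phenyl]ethyl}-3-(triisopropylsilyloxy)phenol, via vinylketene 18 (not isolated), via vinylcyclobutenone 19 (not isolated), via dienylketene 20 (not isolated), via cyclohexadienone 21 (not isolated)
Conditions: toluene (degassed, sealed), 17 (1.3 equiv), 80 °C then 110 °C
Reagents that add atoms: none
Why: Heating opens cyclobutenone 11 by 4π electrocyclic ring opening to vinylketene 18, whose ketene carbonyl carbon is attacked by the oxygen-activated, prenyl-bearing carbon of siloxyalkyne 17 in a regioselective [2+2] cycloaddition that forms C5–C4a and C8a–C8 (cyclobutenone 19). A second 4π opening gives dienylketene 20, and ring A closes as a six-membered carbocycle by 6π electrocyclization (new bond C5–C6) to dienone 21, which tautomerizes to phenol 22. This is the Danheiser benzannulation of cyclobutenones with siloxyalkynes, the established entry to resorcinol monosilyl ethers. No stereocentre is created, and the racemic centre of 11 is erased on aromatization. The selectivity needed is the orientation of the [2+2] step, which the polarization of the siloxyalkyne against the ketene secures, so the silyloxy carbon ends meta to the new hydroxyl and O5 emerges free while the oxygen on C8a is silylated. Outward rotation of the C4 prenyl group in the first ring opening gives the E-vinylketene, which keeps the prenyl CH2 and alkene away from the ketene and so disfavours [1,5]-hydrogen shift and intramolecular cycloaddition.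

Step 9
Reactants: 22 2,6-bis(3-methylbut-2-en-1-yl)-5-{2-[4-(triisopropylsilyloxy)phenyl]ethyl}-3-(triisopropylsilyloxy)phenol
Product: 23 2,6-bis(3-methylbut-2-en-1-yl)-3-(triisopropylsilyloxy)-5-{2-[4-(triisopropylsilyloxy)phenyl]ethyl}phenyl acetate
Conditions: Ac2O, pyridine, DMAP (cat.), CH2Cl2, rt
Reagents that add atoms: acetic anhydride, CC(=O)OC(C)=O
Why: DMAP-catalysed acylation of the only free hydroxyl (O5), which is hindered by two ortho CH2 groups but still acylated by the acylpyridinium species.

Step 10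
Reactants: 23 2,6-bis(3-methylbut-2-en-1-yl)-3-(triisopropylsilyloxy)-5-{2-[4-(triisopropylsilyloxy)phenyl]ethyl}phenyl acetate
Product: 24 3-hydroxy-5-[2-(4-hydroxyphenyl)ethyl]-2,6-bis(3-methylbut-2-en-1-yl)phenyl acetate
Conditions: TBAF, AcOH (1:1), THF, 0 °C → rt
Reagents that add atoms: none
Why: Fluoride-mediated cleavage of both aryl silyl ethers, buffered with acetic acid so that the phenoxides are protonated at once and the aryl acetate is neither cleaved nor transferred.

Step 11
Reactants: 24 3-hydroxy-5-[2-(4-hydroxyphenyl)ethyl]-2,6-bis(3-methylbut-2-en-1-yl)phenyl acetate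
Product: 25 7-[2-(4-hydroxyphenyl)ethyl]-2,2-dimethyl-6-(3-methylbut-2-en-1-yl)-2H-chromen-5-yl acetate
Conditions: PdCl2(MeCN)2 (10 mol%), p-benzoquinone (1.5 equiv), THF, rt → 50 °C
Reagents that add atoms: none
Why: Wacker-type oxidative cyclization in which divalent palladium activates the C4a prenyl alkene, the C8a hydroxyl adds at the dimethyl-substituted carbon (6-endo, Markovnikov) and β-hydride elimination of a benzylic hydrogen gives the 2H-chromene, with benzoquinone reoxidizing palladium; the C6 prenyl group has no free ortho hydroxyl because O5 is acetylated.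

Step 12
Reactants: 25 7-[2-(4-hydroxyphenyl)ethyl]-2,2-dimethyl-6-(3-methylbut-2-en-1-yl)-2H-chromen-5-yl acetate
Product: 26 7-[2-(4-hydroxyphenyl)ethyl]-2,2-dimethyl-6-(3-methylbut-2-en-1-yl)-2H-chromen-5-ol (target)
Conditions: K2CO3, MeOH, rt
Reagents that add atoms: none
Why: Transesterification (methanolysis) of the aryl acetate under mild base, which the chromene and prenyl alkenes tolerate.

**Compound list**

1 | 5-methylhex-4-enoic acid | CC(C)=CCCC(=O)O | starting material
2 | 5-methylhex-4-enoyl chloride | CC(C)=CCCC(=O)Cl | intermediate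
3 | ethoxyacetylene | C#COCC | starting material
4 | (3-methylbut-2-en-1-yl)ketene (5-methylhexa-1,4-dien-1-one) | CC(C)=CCC=C=O | intermediate
5 | 3-ethoxy-4-(3-methylbut-2-en-1-yl)cyclobut-2-en-1-one (racemic) | O=C1C=C(OCC)C1CC=C(C)C | intermediate
6 | 2-(4-hydroxyphenyl)ethanol (tyrosol) | OCCc1ccc(O)cc1 | starting material
7 | 4-(2-iodoethyl)phenol | ICCc1ccc(O)cc1 | intermediate
8 | [4-(2-iodoethyl)phenoxy]triisopropylsilane | ICCc1ccc(O[Si](C(C)C)(C(C)C)C(C)C)cc1 | intermediate
9 | {2-[4-(triisopropylsilyloxy)phenyl]ethyl}lithium | [Li]CCc1ccc(O[Si](C(C)C)(C(C)C)C(C)C)cc1 | intermediate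
10 | 3-ethoxy-4-(3-methylbut-2-en-1-yl)-1-{2-[4-(triisopropylsilyloxy)phenyl]ethyl}cyclobut-2-en-1-ol (racemic diastereomer mixture) | OC1(CCc2ccc(O[Si](C(C)C)(C(C)C)C(C)C)cc2)C=C(OCC)C1CC=C(C)C | intermediate
11 | 4-(3-methylbut-2-en-1-yl)-3-{2-[4-(triisopropylsilyloxy)phenyl]ethyl}cyclobut-2-en-1-one (racemic) | O=C1C=C(CCc2ccc(O[Si](C(C)C)(C(C)C)C(C)C)cc2)C1CC=C(C)C | intermediate
12 | 1-bromo-3-methylbut-2-ene (prenyl bromide) | CC(C)=CCBr | starting material
13 | ethynylmagnesium bromide | C#C[Mg]Br | starting material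
14 | 5-methylhex-4-en-1-yne | CC(C)=CCC#C | intermediate
15 | (5-methylhex-4-en-1-yn-1-yl)lithium | CC(C)=CCC#C[Li] | intermediate
16 | lithium 5-methylhex-4-en-1-yn-1-olate | [Li+].CC(C)=CCC#C[O-] | intermediate
17 | triisopropyl[(5-methylhex-4-en-1-yn-1-yl)oxy]silane | CC(C)=CCC#CO[Si](C(C)C)(C(C)C)C(C)C | intermediate
18 | (3E)-7-methyl-3-{2-[4-(triisopropylsilyloxy)phenyl]ethyl}octa-1,3,6-trien-1-one | O=C=C/C(CCc1ccc(O[Si](C(C)C)(C(C)C)C(C)C)cc1)=C/CC=C(C)C | intermediate
19 | 2-(3-methylbut-2-en-1-yl)-4-{(3E)-7-methyl-1-[4-(triisopropylsilyloxy)phenyl]octa-3,6-dien-3-yl}-3-(triisopropylsilyloxy)cyclobut-2-en-1-one (racemic) | O=C1C(CC=C(C)C)=C(O[Si](C(C)C)(C(C)C)C(C)C)C1/C(CCc2ccc(O[Si](C(C)C)(C(C)C)C(C)C)cc2)=C/CC=C(C)C | intermediate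
20 | (3E,5E)-9-methyl-2-(3-methylbut-2-en-1-yl)-3-(triisopropylsilyloxy)-5-{2-[4-(triisopropylsilyloxy)phenyl]ethyl}deca-1,3,5,8-tetraen-1-one (ketene carbon C2 and C5 cis about C3=C4) | O=C=C(CC=C(C)C)/C(O[Si](C(C)C)(C(C)C)C(C)C)=C\C(CCc1ccc(O[Si](C(C)C)(C(C)C)C(C)C)cc1)=C\CC=C(C)C | intermediate
21 | 2,6-bis(3-methylbut-2-en-1-yl)-3-(triisopropylsilyloxy)-5-{2-[4-(triisopropylsilyloxy)phenyl]ethyl}cyclohexa-2,4-dien-1-one (racemic) | O=C1C(CC=C(C)C)=C(O[Si](C(C)C)(C(C)C)C(C)C)C=C(CCc2ccc(O[Si](C(C)C)(C(C)C)C(C)C)cc2)C1CC=C(C)C | intermediate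
22 | 2,6-bis(3-methylbut-2-en-1-yl)-5-{2-[4-(triisopropylsilyloxy)phenyl]ethyl}-3-(triisopropylsilyloxy)phenol | Oc1c(CC=C(C)C)c(O[Si](C(C)C)(C(C)C)C(C)C)cc(CCc2ccc(O[Si](C(C)C)(C(C)C)C(C)C)cc2)c1CC=C(C)C | intermediate
23 | 2,6-bis(3-methylbut-2-en-1-yl)-3-(triisopropylsilyloxy)-5-{2-[4-(triisopropylsilyloxy)phenyl]ethyl}phenyl acetate | CC(=O)Oc1c(CC=C(C)C)c(O[Si](C(C)C)(C(C)C)C(C)C)cc(CCc2ccc(O[Si](C(C)C)(C(C)C)C(C)C)cc2)c1CC=C(C)C | intermediate
24 | 3-hydroxy-5-[2-(4-hydroxyphenyl)ethyl]-2,6-bis(3-methylbut-2-en-1-yl)phenyl acetate | CC(=O)Oc1c(CC=C(C)C)c(O)cc(CCc2ccc(O)cc2)c1CC=C(C)C | intermediate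
25 | 7-[2-(4-hydroxyphenyl)ethyl]-2,2-dimethyl-6-(3-methylbut-2-en-1-yl)-2H-chromen-5-yl acetate | CC(C)=CCc1c(CCc2ccc(O)cc2)cc2c(c1OC(C)=O)C=CC(C)(C)O2 | intermediate
26 | 7-[2-(4-hydroxyphenyl)ethyl]-2,2-dimethyl-6-(3-methylbut-2-en-1-yl)-2H-chromen-5-ol | CC(C)=CCc1c(CCc2ccc(O)cc2)cc2c(c1O)C=CC(C)(C)O2 | target

**Step count and risks**

Total step count: 12. Longest linear sequence: 8 steps (steps 3, 4, 5, 8, 9, 10, 11, 12; the branch from acid 1 through steps 1, 2 and 5 is equally long).

Steps most likely to fail: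

1. Step 8 (benzannulation). The cascade may stall or be diverted in several ways: dimerization of the vinylketene, inward rotation of the C4 prenyl group followed by [1,5]-hydrogen shift or intramolecular ketene–alkene cycloaddition, or acylation of the product phenol by ketene intermediates. The fallback moves the C6 prenyl group out of the annulation and uses the best-precedented, C4-unsubstituted cyclobutenone class. It sets out from iodide 8 and siloxyalkyne 17 and returns at 22. Organolithium 9, generated from 8 as in step 5, would be added to commercial 3-ethoxycyclobut-2-en-1-one (O=C1C=C(OCC)C1) to give 3-ethoxy-1-{2-[4-(triisopropylsilyloxy)phenyl]ethyl}cyclobut-2-en-1-ol F1. Acid hydrolysis in the same flask would give 3-{2-[4-(triisopropylsilyloxy)phenyl]ethyl}cyclobut-2-en-1-one F2. Heating F2 with 17 in toluene should give 2-(3-methylbut-2-en-1-yl)-5-{2-[4-(triisopropylsilyloxy)phenyl]ethyl}-3-(triisopropylsilyloxy)phenol F3, in which the position that becomes C6 carries hydrogen. Tsuji–Trost O-alkylation of F3 with tert-butyl 2-methylbut-3-en-2-yl carbonate and Pd(PPh3)4 (zerovalent palladium) in THF should give the tertiary allyl ether triisopropyl{2-(3-methylbut-2-en-1-yl)-3-[(2-methylbut-3-en-2-yl)oxy]-5-{2-[4-(triisopropylsilyloxy)phenyl]ethyl}phenoxy}silane F4. Aromatic Claisen rearrangement of F4 in hot toluene can only deliver the prenyl group to the single free ortho position and, after tautomerization, gives 22.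

2. Step 11 (oxidative pyran closure). Closure may take the 5-exo course to an isopropenyl dihydrobenzofuran; palladium may shift either prenyl double bond; or adventitious acid may close the ring without oxidation to the chroman. The fallback replaces the palladium step by selenoetherification and selenoxide elimination; it sets out from 24 and returns at 25. N-(Phenylseleno)phthalimide with catalytic camphorsulfonic acid in CH2Cl2 should close the ring in the 6-endo sense to give racemic 7-[2-(4-hydroxyphenyl)ethyl]-2,2-dimethyl-6-(3-methylbut-2-en-1-yl)-3-(phenylselanyl)-3,4-dihydro-2H-chromen-5-yl acetate F5. Oxidation with NaIO4 in aqueous THF would give the selenoxide 7-[2-(4-hydroxyphenyl)ethyl]-2,2-dimethyl-6-(3-methylbut-2-en-1-yl)-3-(phenylseleninyl)-3,4-dihydro-2H-chromen-5-yl acetate F6. Syn-elimination from F6 can only go toward C4, because C2 is quaternary, and gives 25.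

3. Step 7 (siloxyalkyne formation). The base may deprotonate the doubly activated C3 methylene and isomerize the skipped enyne, oxygen transfer to the acetylide may be incomplete, or the ynolate may be silylated on carbon. The fallback avoids the terminal enyne and reaches the same ynolate from an α,α-dibromo ester; it sets out from acid 1 and returns at ynolate 16, which is silylated to 17 as in step 7. Acid-catalysed esterification of 1 with ethanol would give ethyl 5-methylhex-4-enoate F7. Enolization with LiN(iPr)2 and bromination with 1,2-dibromotetrachloroethane would give racemic ethyl 2-bromo-5-methylhex-4-enoate F8, and a second enolization and bromination would give ethyl 2,2-dibromo-5-methylhex-4-enoate F9. Treatment of F9 with t-BuLi (4 equiv) in THF at −78 → 0 °C should effect double bromine–lithium exchange and loss of lithium ethoxide from the ester dianion to give 16.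

**Further compounds**

F1 | step 8 | 3-ethoxy-1-{2-[4-(triisopropylsilyloxy)phenyl]ethyl}cyclobut-2-en-1-ol | OC1(CCc2ccc(O[Si](C(C)C)(C(C)C)C(C)C)cc2)C=C(OCC)C1
F2 | step 8 | 3-{2-[4-(triisopropylsilyloxy)phenyl]ethyl}cyclobut-2-en-1-one | O=C1C=C(CCc2ccc(O[Si](C(C)C)(C(C)C)C(C)C)cc2)C1
F3 | step 8 | 2-(3-methylbut-2-en-1-yl)-5-{2-[4-(triisopropylsilyloxy)phenyl]ethyl}-3-(triisopropylsilyloxy)phenol | Oc1cc(CCc2ccc(O[Si](C(C)C)(C(C)C)C(C)C)cc2)cc(O[Si](C(C)C)(C(C)C)C(C)C)c1CC=C(C)C
F4 | step 8 | triisopropyl{2-(3-methylbut-2-en-1-yl)-3-[(2-methylbut-3-en-2-yl)oxy]-5-{2-[4-(triisopropylsilyloxy)phenyl]ethyl}phenoxy}silane | C=CC(C)(C)Oc1cc(CCc2ccc(O[Si](C(C)C)(C(C)C)C(C)C)cc2)cc(O[Si](C(C)C)(C(C)C)C(C)C)c1CC=C(C)C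
F5 | step 11 | 7-[2-(4-hydroxyphenyl)ethyl]-2,2-dimethyl-6-(3-methylbut-2-en-1-yl)-3-(phenylselanyl)-3,4-dihydro-2H-chromen-5-yl acetate (racemic) | CC(C)=CCc1c(CCc2ccc(O)cc2)cc2c(c1OC(C)=O)CC([Se]c1ccccc1)C(C)(C)O2
F6 | step 11 | 7-[2-(4-hydroxyphenyl)ethyl]-2,2-dimethyl-6-(3-methylbut-2-en-1-yl)-3-(phenylseleninyl)-3,4-dihydro-2H-chromen-5-yl acetate (racemic, mixture at selenium) | CC(C)=CCc1c(CCc2ccc(O)cc2)cc2c(c1OC(C)=O)CC([Se](=O)c1ccccc1)C(C)(C)O2
F7 | step 7 | ethyl 5-methylhex-4-enoate | CCOC(=O)CCC=C(C)C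
F8 | step 7 | ethyl 2-bromo-5-methylhex-4-enoate (racemic) | CCOC(=O)C(Br)CC=C(C)C
F9 | step 7 | ethyl 2,2-dibromo-5-methylhex-4-enoate | CCOC(=O)C(Br)(Br)CC=C(C)C
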